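The constants are those of an exercise; what happens was integrated by code.

I began from 4.18, the split S of the blue flask: the rate constant k_T of the step to target times the reagent concentration, divided by the rate constant k_Q of the step to side product, or the parts of starting material going to target for each part going to side product. This is a selectivity factor, and it moves with the reagent.

| setting | teal | amber | blue |
|---|---|---|---|
| starting material | 0.010 M | 0.010 M | 0.010 M |
| reagent | 31.0 mM | 5.00 mM | 12.0 mM |
| time | 15 s | 15 s | 15 s |

    starting material → side product (k1 = 0.025 /s)
    target → over-reaction product (k2 = 0.048 /s)
    starting material + reagent → target (k3 = 8.7 /M/s)
    crystals ⇌ target, rate k4*(cs4 - [target]) while solid is left; crystals form when [target] > cs4 (cs4 = 2.2 mM, k4 = 4.5 /s)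

- amounts and yields of target count crystals too
- given per volume of solution although it is solid: crystals
- run time (teal): 15 s

1. which of the two there is more of at the end, teal (target / side product)
2. which of the two there is more of at the end, amber (target / side product)
3. which of the two there is more of at the end, blue (target / side product)
4. target at the end, in percent of the starting material charged, teal
5. target at the end, in percent of the starting material charged, amber
6. target at the end, in percent of the starting material charged, blue

The bench rule is pseudo-first-order: hold the reagent at its charge and reckon the fraction of starting material left, f = exp(−(k_Q + k_T[reagent])t). Over 15 s this gave me f = 1.20% in teal, 14.4% in blue and 35.8% in amber, with S at 10.8 in teal and 1.74 in amber.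

The rule wants reagent far in excess, so its border is the ratio of reagent to starting material charged: 3.10 in teal, 1.20 in blue and 0.500 in amber. Teal's ratio, the highest, is still below 10, so I read each f as a floor and each S as a ceiling. In amber the reagent is the limiting reagent, and with the reagent at half of its charge, S there falls to 0.870, below one. But S tells what is made and not what stays, and dissolved target has a half-life of 14 s by over-reaction, comparable to the run. So I called target ahead in teal and blue, where S stands well above one, and side product ahead in amber, where S between 1.74 and 0.870 gives neither product a clear lead and my call rested on that loss of target. I gave no yields.

The forecast named target for teal, side product for amber and target for blue, with target at 71% (67% to 75%), 18.6% (16.5% to 21%) and 43% (39% to 46%) in the same order, on the grounds that “Reagent level sets how well the bimolecular step beats the first-order loss of starting material”.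

The flasks gave target at 71.7% in teal, 18.9% in amber and 42.9% in blue, and the larger of the two was target in teal, side product in amber and target in blue. Blue kept 52.0% of its reagent, and its target and over-reaction product together stood at 3.07 times its side product, against 3.18 for S at the mean of charged and final reagent. For the neighbour of blue charged with 0.030 M of reagent, ending at 71.0% of it, the same S is 8.93, and that flask ended with 71.1% target, 15.9% over-reaction product and 9.83% side product.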